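The C-8 O-acyl bond is cut last (elemane numbering). Before it come the two exocyclic methylenes: C-3 from Mannich methylenation of a C-5–CH2–CHO arm, and C-13 from loss of AcOH from an α-CH2OAc lactone. The cyclohexane is then cut at C-8–C-9 and C-5–C-10 in one operation.
Enabling feature: in the six-membered ring the C-8 carbinol is joined through C-9H2 to quaternary C-10. C-10 bears the C-1=C-2 vinyl group and is bonded to C-5 with its C-4–C-15 aldehyde arm. The array C8(OH)–C9–C10(C1=C2)–C5–C4–C15HO is the retron of two consecutive allyl transpositions of a but-3-ene-1,2-diyl dianion equivalent onto a 1,4-bis-electrophile (aldehyde C-8, enal β-carbon C-5), which the γ-lactone ring holds trans on C-7 and C-6.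
Fragments: the five-carbon allylboronate 20 (C-9, C-10, C-14, C-1, C-2; boron on C-1, SiMe3 on C-2, OAc already on C-14) and lactone aldehyde 10 (C-4 to C-8, C-11 to C-13, C-15; enal masked as its dimethyl acetal).
Forward order: γ-lactone ring from the chiral pool (steps 1–6), cyclohexane ring by the annulation (step 13), both methylenes (step 14), C-8 ester (step 17), desilylation (step 18).
Stereochemistry: C-6 comes from butenolide 1. C-7 (and temporary C-11) come from anti conjugate addition and anti trapping. C-8 comes by chirality transfer from C-1 of 20, which is set with (+)-sparteine. C-5 and C-10 come from the chair-like ring closure on the trans-lactone template.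

Key step: step 13

Remark: elemane numbering is used for all intermediates. The temporary stereocentres C-11 (erased in step 14) and C-1 of 20 (erased in step 13) are drawn as expected from the steps that set them.

Step 1
Reactants: 1 (S)-5-(hydroxymethyl)furan-2(5H)-one
Product: 2 (S)-5-[(tert-butyldimethylsilyloxy)methyl]furan-2(5H)-one
Conditions: TBSCl, imidazole, CH2Cl2, 0 °C to rt
Reagents that add atoms: tert-butyldimethylsilyl chloride, CC(C)(C)[Si](C)(C)Cl
Why: Routine silylation of the primary alcohol places a bulky group on C-5 next to the chiral-pool stereocentre C-6, which will shield one face of the butenolide in step 2.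

Step 2
Reactants: 2 (S)-5-[(tert-butyldimethylsilyloxy)methyl]furan-2(5H)-one
Product: 5 (3R,4S,5S)-3-(acetoxymethyl)-5-[(tert-butyldimethylsilyloxy)methyl]-4-(2-methylprop-1-enyl)dihydrofuran-2(3H)-one, via magnesium enolate 3 (not isolated), via bromomagnesium alkoxide 4 (not isolated)
Conditions: Me2C=CHMgBr, CuBr·SMe2 (cat.), THF, −78 °C; CH2O (monomer in THF), −78 to −40 °C; Ac2O, DMAP (cat.), −40 °C to rt
Reagents that add atoms: 2-methylprop-1-enylmagnesium bromide, CC(C)=C[Mg]Br; formaldehyde, C=O; acetic anhydride, CC(=O)OC(C)=O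
Why: Copper-catalysed conjugate addition occurs anti to the C-6 substituent (sets C-7), the enolate is hydroxymethylated anti to the new alkenyl group (tandem conjugate addition–aldol, temporary C-11 centre) and the alkoxide is acetylated in the same flask, so C-8 (masked as an isobutenyl group) and C-13 (masked as CH2OAc) enter together.

Step 3
Reactants: 5 (3R,4S,5S)-3-(acetoxymethyl)-5-[(tert-butyldimethylsilyloxy)methyl]-4-(2-methylprop-1-enyl)dihydrofuran-2(3H)-one
Product: 6 (3R,4S,5S)-3-(acetoxymethyl)-5-(hydroxymethyl)-4-(2-methylprop-1-enyl)dihydrofuran-2(3H)-one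
Conditions: HF·pyridine, THF, 0 °C to rt
Reagents that add atoms: none
Why: Acidic fluoride desilylation frees the C-5 alcohol while avoiding the basic conditions that would expel the β-acetoxy group (E1cB).

Step 4
Reactants: 6 (3R,4S,5S)-3-(acetoxymethyl)-5-(hydroxymethyl)-4-(2-methylprop-1-enyl)dihydrofuran-2(3H)-one
Product: 8 (3R,4S,5R)-3-(acetoxymethyl)-4-(2-methylprop-1-enyl)-5-[(E)-3-oxoprop-1-enyl]dihydrofuran-2(3H)-one, via lactone carbaldehyde 7 (not isolated)
Conditions: Dess–Martin periodinane, CH2Cl2, 0 °C; then Ph3P=CHCHO, rt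
Reagents that add atoms: (triphenylphosphoranylidene)acetaldehyde, O=CC=P(c1ccccc1)(c1ccccc1)c1ccccc1
Why: Dess–Martin oxidation followed in the same flask by Wittig olefination with the stabilised ylide should give the (E)-enal and spares isolation of the epimerisable α-acyloxy aldehyde 7, so C-6 is kept.

Step 5
Reactants: 8 (3R,4S,5R)-3-(acetoxymethyl)-4-(2-methylprop-1-enyl)-5-[(E)-3-oxoprop-1-enyl]dihydrofuran-2(3H)-one
Product: 9 (3R,4S,5R)-3-(acetoxymethyl)-5-[(E)-3,3-dimethoxyprop-1-enyl]-4-(2-methylprop-1-enyl)dihydrofuran-2(3H)-one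
Conditions: HC(OMe)3, PPTS (cat.), CH2Cl2, rt
Reagents that add atoms: trimethyl orthoformate, COC(OC)OC
Why: Acid-catalysed acetalisation with an orthoformate masks C-15 so that C-8 will be the only free aldehyde in step 13 and stores the enal as the precursor of an alkoxyallyl cation.

Step 6
Reactants: 9 (3R,4S,5R)-3-(acetoxymethyl)-5-[(E)-3,3-dimethoxyprop-1-enyl]-4-(2-methylprop-1-enyl)dihydrofuran-2(3H)-one
Product: 10 (3R,4S,5R)-3-(acetoxymethyl)-5-[(E)-3,3-dimethoxyprop-1-enyl]-4-formyldihydrofuran-2(3H)-one
Conditions: O3 (1 equiv), CH2Cl2, −78 °C; then Me2S, −78 °C to rt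
Reagents that add atoms: ozone, [O-][O+]=O
Why: Ozonolysis with one equivalent of ozone should cleave the electron-rich trisubstituted isobutenyl alkene in preference to the disubstituted C-4=C-5 alkene, which is deactivated by two allylic C–O groups, and unveils the C-8 aldehyde with C-7 in its thermodynamically preferred trans arrangement.

Step 7
Reactants: 11 2-bromoprop-2-en-1-ol
Product: 12 (2-bromoallyloxy)triethylsilane
Conditions: TESCl, imidazole, CH2Cl2, 0 °C
Reagents that add atoms: chlorotriethylsilane, CC[Si](CC)(CC)Cl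
Why: Routine silylation gives an ether that survives palladium catalysis and organolithium chemistry yet is removed under very mild acid in step 11.

Step 8
Reactants: 12 (2-bromoallyloxy)triethylsilane
Product: 13 triethyl{[2-(4,4,5,5-tetramethyl-1,3,2-dioxaborolan-2-yl)allyl]oxy}silane
Conditions: B2pin2, PdCl2(PPh3)2 (cat.), PPh3 (cat.), KOPh, toluene, 50 °C
Reagents that add atoms: bis(pinacolato)diboron, CC1(C)OB(OC1(C)C)B1OC(C)(C)C(C)(C)O1
Why: Miyaura borylation of the alkenyl bromide (oxidative addition, transmetallation with the phenoxide-activated diboron, reductive elimination) gives the 1,1-disubstituted alkenylboronate.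

Step 9
Reactants: 14 2-(trimethylsilyl)ethanol
Product: 15 2-(trimethylsilyl)ethyl N,N-diisopropylcarbamate
Conditions: iPr2NC(O)Cl, Et3N, CH2Cl2, reflux
Reagents that add atoms: N,N-diisopropylcarbamoyl chloride, CC(C)N(C(C)C)C(=O)Cl
Why: Carbamoylation of the primary alcohol installs the directing and leaving group needed for α-lithiation.

Step 10
Reactants: 15 2-(trimethylsilyl)ethyl N,N-diisopropylcarbamate; 13 triethyl{[2-(4,4,5,5-tetramethyl-1,3,2-dioxaborolan-2-yl)allyl]oxy}silane
Product: 18 (R)-allylboronate triethylsilyl ether CH2=C(CH2OTES)–CH(Bpin)–CH2SiMe3, via lithiated carbamate 16 (not isolated), via boronate complex 17 (not isolated)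
Conditions: s-BuLi, (+)-sparteine, Et2O, −78 °C; then 13, −78 °C; then reflux
Reagents that add atoms: none
Why: Lithiation–borylation: sparteine-mediated enantioselective α-deprotonation gives (R)-16, borylation proceeds with retention and the Matteson-type 1,2-metallate rearrangement of 17 moves the alkenyl group from boron to carbon with inversion, which sets (R)-C-1.

Step 11
Reactants: 18 (R)-allylboronate triethylsilyl ether
Product: 19 (R)-allylboronate alcohol CH2=C(CH2OH)–CH(Bpin)–CH2SiMe3
Conditions: PPTS (cat.), MeOH, 0 °C to rt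
Reagents that add atoms: none
Why: Mild acid-catalysed methanolysis removes the triethylsilyl ether selectively, since the C–SiMe3 bond and the pinacol allylboronate are inert to PPTS.

Step 12
Reactants: 19 (R)-allylboronate alcohol
Product: 20 (R)-allylboronate acetate CH2=C(CH2OAc)–CH(Bpin)–CH2SiMe3
Conditions: Ac2O, pyridine, DMAP (cat.), CH2Cl2, 0 °C
Reagents that add atoms: acetic anhydride, CC(=O)OC(C)=O
Why: Standard acetylation installs the C-14 acetate of the target before the fragments are joined, so that a free C-14 hydroxyl never meets the C-15 aldehyde (lactol formation is avoided).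

Step 13
Reactants: 10 (3R,4S,5R)-3-(acetoxymethyl)-5-[(E)-3,3-dimethoxyprop-1-enyl]-4-formyldihydrofuran-2(3H)-one; 20 (R)-allylboronate acetate
Product: 23 13,14-diacetoxy-8α-hydroxy-15-oxo-3-nor-11βH-elem-1-en-6α,12-olide, via allylsilane borate 21 (not isolated), via bicyclic enol ether 22 (not isolated)
Conditions: 10, 20 (1.3 equiv), 4 Å MS, CH2Cl2, rt to 40 °C; then 2,6-di-tert-butylpyridine, Me3SiOTf (cat.), −78 °C; then 1 M HCl, THF, 0 °C
Reagents that add atoms: water, O
Why: Proposed new method: reagent 20 acts as a but-3-ene-1,2-diyl 1,2-dianion equivalent that is unmasked by two consecutive allyl transpositions, the closest known reaction types being the tandem double allylation of dicarbonyl compounds with vicinal bis(boronates) and the intramolecular Hosomi–Sakurai reaction. First, C-9 of the allylboronate adds to the only free aldehyde (C-8; the enal is masked as its acetal, and lactone and acetates are inert to boronates) through a closed six-membered chair transition state with the lactone residue equatorial and CH2SiMe3 axial (it avoids 1,2-strain with CH2OAc), so the (R)-centre C-1 is traded for the (8S)-carbinol and for a C-10=C-1 bond that holds CH2SiMe3 cis to C-9, which converts the unreactive β-silyl boronate into allylsilane 21. Second, Me3SiOTf ionises the allylic acetal to a 1-methoxyallyl cation and C-10 attacks its C-5 terminus in an anti-SE2′, 6-exo-trig closure of the cyclohexane (attack at C-15 would need an eight-membered ring holding an E alkene), which releases Me3SiOMe, regenerates Me3SiOTf and leaves the vinyl group and enol ether 22; aqueous acid then gives aldehyde 23. C-5 and C-10 are set in a chair-like transition state locked by the trans-fused lactone: C-8–O and the C-4 arm lie equatorial (H-5 axial, anti to H-6), and the forming vinyl arm should also lie equatorial because an axial C-1 would push its cis CH2SiMe3 group over the ring against H-8 and H-6, so CH2OAc ends axial as in the target. The step needs chemoselectivity between two aldehyde carbons (secured by the acetal), acetal ionisation faster than 1,4-elimination of Me3Si and the allylic acetate (secured by catalytic Me3SiOTf at −78 °C) and no protodesilylation (secured by the hindered base).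

Step 14
Reactants: 23 13,14-diacetoxy-8α-hydroxy-15-oxo-3-nor-11βH-elem-1-en-6α,12-olide
Product: 25 14-acetoxy-8α-hydroxy-15-oxoelema-1,3,11(13)-trien-6α,12-olide, via acetoxymethyl enal 24 (not isolated)
Conditions: CH2=NMe2+ I− (excess), Et3N, CH2Cl2, rt; then DBU, 0 °C
Reagents that add atoms: N,N-dimethylmethyleneiminium iodide (Eschenmoser's salt), C=[N+](C)C.[I-]
Why: Mannich α-methylenation of the aldehyde (enol addition to the iminium salt, then amine elimination) installs C-3, and DBU then expels acetate from the α-acetoxymethyl lactone (E1cB) to give the C-11=C-13 methylene, which erases the temporary C-11 centre and touches no other stereocentre.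

Step 15
Reactants: 26 ethyl 2-(hydroxymethyl)acrylate
Product: 27 ethyl 2-[(tert-butyldimethylsilyloxy)methyl]acrylate
Conditions: TBSCl, imidazole, CH2Cl2, 0 °C to rt
Reagents that add atoms: tert-butyldimethylsilyl chloride, CC(C)(C)[Si](C)(C)Cl
Why: Routine silylation protects the allylic hydroxyl of the acrylate.

Step 16
Reactants: 27 ethyl 2-[(tert-butyldimethylsilyloxy)methyl]acrylate
Product: 28 2-[(tert-butyldimethylsilyloxy)methyl]acrylic acid
Conditions: LiOH, THF/H2O, 0 °C; then 1 M HCl to pH 4
Reagents that add atoms: lithium hydroxide, [Li+].[OH-]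
Why: Saponification of the ethyl ester followed by careful acidification gives the free acid with the silyl ether intact.

Step 17
Reactants: 25 14-acetoxy-8α-hydroxy-15-oxoelema-1,3,11(13)-trien-6α,12-olide; 28 2-[(tert-butyldimethylsilyloxy)methyl]acrylic acid
Product: 30 tert-butyldimethylsilyl ether of the target, via mixed anhydride 29 (not isolated)
Conditions: 28, 2,4,6-Cl3C6H2COCl, Et3N, toluene, rt; then 25, DMAP, rt
Reagents that add atoms: none
Why: Yamaguchi esterification through mixed anhydride 29 acylates the hindered equatorial 8α-hydroxyl under mild conditions with retention at C-8.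

Step 18
Reactants: 30 tert-butyldimethylsilyl ether of the target
Product: 31 14-acetoxy-8α-[2-(hydroxymethyl)acryloyloxy]-15-oxoelema-1,3,11(13)-trien-6α,12-olide (target)
Conditions: HF·pyridine, pyridine, THF, 0 °C
Reagents that add atoms: none
Why: Buffered fluoride desilylation frees the primary allylic alcohol without affecting acetate, ester, lactone or enal, and gives the target.

Compound list
1 | (S)-5-(hydroxymethyl)furan-2(5H)-one | C1=CC(=O)O[C@@H]1CO | starting material
2 | (S)-5-[(tert-butyldimethylsilyloxy)methyl]furan-2(5H)-one | C1=CC(=O)O[C@@H]1CO[Si](C)(C)C(C)(C)C | intermediate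
3 | bromomagnesium enolate of the conjugate adduct (alkenyl group trans to CH2OTBS) | CC(C)=C[C@H]1C=C(O[Mg]Br)O[C@@H]1CO[Si](C)(C)C(C)(C)C | intermediate
4 | bromomagnesium alkoxide of the α-hydroxymethyl lactone (3,4-trans, 4,5-trans) | CC(C)=C[C@H]1[C@H](CO[Mg]Br)C(=O)O[C@@H]1CO[Si](C)(C)C(C)(C)C | intermediate
5 | (3R,4S,5S)-3-(acetoxymethyl)-5-[(tert-butyldimethylsilyloxy)methyl]-4-(2-methylprop-1-enyl)dihydrofuran-2(3H)-one | CC(C)=C[C@H]1[C@H](COC(C)=O)C(=O)O[C@@H]1CO[Si](C)(C)C(C)(C)C | intermediate
6 | (3R,4S,5S)-3-(acetoxymethyl)-5-(hydroxymethyl)-4-(2-methylprop-1-enyl)dihydrofuran-2(3H)-one | CC(C)=C[C@H]1[C@H](COC(C)=O)C(=O)O[C@@H]1CO | intermediate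
7 | lactone carbaldehyde (CH2OH of 6 oxidised to CHO, configuration as in 6) | CC(C)=C[C@H]1[C@H](COC(C)=O)C(=O)O[C@@H]1C=O | intermediate
8 | (3R,4S,5R)-3-(acetoxymethyl)-4-(2-methylprop-1-enyl)-5-[(E)-3-oxoprop-1-enyl]dihydrofuran-2(3H)-one | CC(C)=C[C@H]1[C@H](COC(C)=O)C(=O)O[C@@H]1/C=C/C=O | intermediate
9 | (3R,4S,5R)-3-(acetoxymethyl)-5-[(E)-3,3-dimethoxyprop-1-enyl]-4-(2-methylprop-1-enyl)dihydrofuran-2(3H)-one | CC(C)=C[C@H]1[C@H](COC(C)=O)C(=O)O[C@@H]1/C=C/C(OC)OC | intermediate
10 | (3R,4S,5R)-3-(acetoxymethyl)-5-[(E)-3,3-dimethoxyprop-1-enyl]-4-formyldihydrofuran-2(3H)-one | O=C[C@H]1[C@H](COC(C)=O)C(=O)O[C@@H]1/C=C/C(OC)OC | intermediate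
11 | 2-bromoprop-2-en-1-ol | OCC(Br)=C | starting material
12 | (2-bromoallyloxy)triethylsilane | C=C(Br)CO[Si](CC)(CC)CC | intermediate
13 | triethyl{[2-(4,4,5,5-tetramethyl-1,3,2-dioxaborolan-2-yl)allyl]oxy}silane | C=C(CO[Si](CC)(CC)CC)B1OC(C)(C)C(C)(C)O1 | intermediate
14 | 2-(trimethylsilyl)ethanol | C[Si](C)(C)CCO | starting material
15 | 2-(trimethylsilyl)ethyl N,N-diisopropylcarbamate | C[Si](C)(C)CCOC(=O)N(C(C)C)C(C)C | intermediate
16 | (R)-1-lithio-2-(trimethylsilyl)ethyl N,N-diisopropylcarbamate, as its (+)-sparteine complex | C[Si](C)(C)C[C@@H]([Li])OC(=O)N(C(C)C)C(C)C | intermediate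
17 | lithium boronate complex from 16 and 13 (retention at carbon) | C[Si](C)(C)C[C@@H]([B-]1(OC(C)(C)C(C)(C)O1)C(=C)CO[Si](CC)(CC)CC)OC(=O)N(C(C)C)C(C)C.[Li+] | intermediate
18 | (R)-CH2=C(CH2OTES)–CH(Bpin)–CH2SiMe3 | C[Si](C)(C)C[C@H](B1OC(C)(C)C(C)(C)O1)C(=C)CO[Si](CC)(CC)CC | intermediate
19 | (R)-CH2=C(CH2OH)–CH(Bpin)–CH2SiMe3 | C[Si](C)(C)C[C@H](B1OC(C)(C)C(C)(C)O1)C(=C)CO | intermediate
20 | (R)-CH2=C(CH2OAc)–CH(Bpin)–CH2SiMe3 | C[Si](C)(C)C[C@H](B1OC(C)(C)C(C)(C)O1)C(=C)COC(C)=O | intermediate
21 | allylsilane borate: lactone 10 extended at C-8 to (8S)-CH(OBpin)–CH2–C(CH2OAc)=CH–CH2SiMe3, with CH2SiMe3 cis to C-9 (E by CIP) | C[Si](C)(C)C/C=C(/COC(C)=O)C[C@H](OB1OC(C)(C)C(C)(C)O1)[C@H]2[C@H](COC(C)=O)C(=O)O[C@@H]2/C=C/C(OC)OC | intermediate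
22 | bicyclic enol ether: 8α-OBpin, 10α-vinyl, 10β-CH2OAc, 5β-[(E)-2-methoxyvinyl], 11α-CH2OAc, trans-fused 6α,12-olide | C=C[C@]1(COC(C)=O)C[C@H](OB3OC(C)(C)C(C)(C)O3)[C@H]2[C@H](COC(C)=O)C(=O)O[C@@H]2[C@H]1/C=C/OC | intermediate
23 | 13,14-diacetoxy-8α-hydroxy-15-oxo-3-nor-11βH-elem-1-en-6α,12-olide (H-5α, H-6β, H-7α, H-8β, 10β-CH2OAc) | C=C[C@]1(COC(C)=O)C[C@H](O)[C@H]2[C@H](COC(C)=O)C(=O)O[C@@H]2[C@H]1CC=O | intermediate
24 | 13,14-diacetoxy-8α-hydroxy-15-oxo-11βH-elema-1,3-dien-6α,12-olide | C=C[C@]1(COC(C)=O)C[C@H](O)[C@H]2[C@H](COC(C)=O)C(=O)O[C@@H]2[C@H]1C(=C)C=O | intermediate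
25 | 14-acetoxy-8α-hydroxy-15-oxoelema-1,3,11(13)-trien-6α,12-olide | C=C[C@]1(COC(C)=O)C[C@H](O)[C@H]2C(=C)C(=O)O[C@@H]2[C@H]1C(=C)C=O | intermediate
26 | ethyl 2-(hydroxymethyl)acrylate | C=C(CO)C(=O)OCC | starting material
27 | ethyl 2-[(tert-butyldimethylsilyloxy)methyl]acrylate | C=C(CO[Si](C)(C)C(C)(C)C)C(=O)OCC | intermediate
28 | 2-[(tert-butyldimethylsilyloxy)methyl]acrylic acid | C=C(CO[Si](C)(C)C(C)(C)C)C(=O)O | intermediate
29 | mixed anhydride of 28 and 2,4,6-trichlorobenzoic acid | C=C(CO[Si](C)(C)C(C)(C)C)C(=O)OC(=O)c1c(Cl)cc(Cl)cc1Cl | intermediate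
30 | 14-acetoxy-8α-{2-[(tert-butyldimethylsilyloxy)methyl]acryloyloxy}-15-oxoelema-1,3,11(13)-trien-6α,12-olide | C=C[C@]1(COC(C)=O)C[C@H](OC(=O)C(=C)CO[Si](C)(C)C(C)(C)C)[C@H]2C(=C)C(=O)O[C@@H]2[C@H]1C(=C)C=O | intermediate
31 | (5R,6R,7R,8S,10R)-14-acetoxy-8α-[2-(hydroxymethyl)acryloyloxy]-15-oxoelema-1,3,11(13)-trien-6α,12-olide | C=C[C@]1(COC(C)=O)C[C@H](OC(=O)C(=C)CO)[C@H]2C(=C)C(=O)O[C@@H]2[C@H]1C(=C)C=O | target

Total step count: 18. Longest linear sequence: 10 steps (1, 2, 3, 4, 5, 6, 13, 14, 17, 18).

Steps most likely to fail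

Step 13 (bears the label). What may go wrong:
- a slow allylboration that allows epimerisation at C-7
- a mismatch between reagent control and the intrinsic facial bias of the aldehyde
- 1,4-elimination of silyl and acetate groups
- protodesilylation
- poor facial selectivity at C-10 in the ring closure

The fallback sets out from 10 and 20 and comes back at 23. It separates the two bond formations and runs each as a known reaction on an isolated compound. Thermal allylboration of 10 with 20, followed by hydrolytic work-up of borate 21, gives the homoallylic alcohol acetal F1. Mild hydrolysis (PPTS, wet acetone) frees the hydroxy allylsilane enal F2. A classical Lewis-acid-promoted intramolecular Hosomi–Sakurai 1,4-addition to the enal (EtAlCl2, CH2Cl2, −78 °C) then closes C-5–C-10 and gives 23 after protonation of the aluminium enolate.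

Step 10. What may go wrong: β-elimination of the silyl and carbamate groups from the boronate complex in place of 1,2-migration, or incomplete or poorly selective lithiation of the β-silyl carbamate. The fallback sets out from 13 and comes back at 23. It places silicon on the nucleophile instead of next to the leaving group.
- Matteson homologation of 13 (LiCHCl2 from CH2Cl2 and n-BuLi, −100 °C, then ZnCl2) gives the racemic α-chloroallylboronate F3.
- Me3SiCH2MgCl displaces chloride by 1,2-migration to give the racemic silyl ether boronate F4.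
- The conditions of steps 11 and 12 give the racemic alcohol boronate F5 and the racemic acetate boronate F6.
- F6 is used in excess in step 13.

C-1 is erased there and 10 is a single enantiomer, so 23 stays enantiopure. C-8 selectivity then rests on the faster reaction of the matched enantiomer.

Step 14. What may go wrong: conjugate addition of liberated dimethylamine to the new acceptors, base-induced migration of the C-4 methylene into conjugation at C-5, or translactonisation towards the free C-8 hydroxyl. The fallback sets out from 23 and comes back at 30. The aldehyde alone is methylenated with a catalytic amine (aqueous CH2O, pyrrolidine and propionic acid as catalysts, iPrOH, 45 °C) and 24 is isolated. The C-8 hydroxyl of 24 is esterified with 28 under the conditions of step 17 to give the acetoxymethyl lactone ester F7. Only then is acetate expelled with DBU (CH2Cl2, 0 °C), now with no free hydroxyl and no secondary amine present, to give 30.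

Further compounds
F1 | step 13 | homoallylic alcohol acetal (free 8-OH form of 21) | C[Si](C)(C)C/C=C(/COC(C)=O)C[C@H](O)[C@H]1[C@H](COC(C)=O)C(=O)O[C@@H]1/C=C/C(OC)OC
F2 | step 13 | hydroxy allylsilane enal | C[Si](C)(C)C/C=C(/COC(C)=O)C[C@H](O)[C@H]1[C@H](COC(C)=O)C(=O)O[C@@H]1/C=C/C=O
F3 | step 10 | racemic α-chloroallylboronate | C=C(CO[Si](CC)(CC)CC)C(Cl)B1OC(C)(C)C(C)(C)O1
F4 | step 10 | racemic silyl ether boronate (racemate of 18) | C[Si](C)(C)CC(B1OC(C)(C)C(C)(C)O1)C(=C)CO[Si](CC)(CC)CC
F5 | step 10 | racemic alcohol boronate (racemate of 19) | C[Si](C)(C)CC(B1OC(C)(C)C(C)(C)O1)C(=C)CO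
F6 | step 10 | racemic acetate boronate (racemate of 20) | C[Si](C)(C)CC(B1OC(C)(C)C(C)(C)O1)C(=C)COC(C)=O
F7 | step 14 | acetoxymethyl lactone ester | C=C[C@]1(COC(C)=O)C[C@H](OC(=O)C(=C)CO[Si](C)(C)C(C)(C)C)[C@H]2[C@H](COC(C)=O)C(=O)O[C@@H]2[C@H]1C(=C)C=O
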